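**Retrosynthetic overview**
1. The target comes from late acylations of a cis-fused dauc-8-ene core (tigloyl chloride at 10-OH, acetyl-protected 4-hydroxybenzoyl chloride at 6-OH) and an oxazaborolidine reduction of a C10 enone.
2. The 6-OH/C7H2/enone unit comes from Pd–formate hydrogenolysis of a γ,δ-epoxy enone; the epoxide is placed by the 4-OH; the angular CH3 and C10=O come from opening a C1/C10 siloxycyclopropane.
3. The C4 carbinol comes from isopropyl addition to the cyclopentanone; the cyclopropane comes from Simmons–Smith reaction of a silyl enol ether.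
4. The hydroazulene comes from an enantioselective intramolecular Buchner reaction of an aryl diazoketone: the benzene ring of m-cresol is dearomatised and expanded to the seven-membered ring while the five-membered ring closes in the same step. Its C5–H stereocentre then controls C1, C4 and C6 by relay, while C10 is set by the oxazaborolidine reagent.
5. The diazoketone comes from m-cresol and acrylic acid via a dihydrocoumarin; no further ring construction follows the Buchner step.

The enantiomer of the tert-butyl-bis(oxazoline) ligand that gives the (8aR) azulenone 10 is chosen by trial.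

Numbering used in names: daucane locants. C1 is the ring-fusion carbon that carries the angular CH3 (C15); C2 and C3 are CH2; C4 carries OH and isopropyl; C5 is the ring-fusion CH; C6–C10 run round the seven-membered ring (C8 carries CH3, C10 is bonded to C1). All selectivities below are predictions from precedent types and conformational reasoning, not tested results.

**Step 1**
Reactants: 1 3-methylphenol (m-cresol); 2 acrylic acid
Product: 3 7-methyl-3,4-dihydro-2H-chromen-2-one
Conditions: CF3SO3H (10 mol%), toluene, 110 °C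
Reagents that add atoms: none
Why: Acid-catalysed Friedel–Crafts hydroarylation of acrylic acid with lactonisation (dihydrocoumarin synthesis); the C–C bond forms ortho to OH and para to CH3, the less hindered ortho site, and no stereocentre is formed.

**Step 2**
Reactants: 3 7-methyl-3,4-dihydro-2H-chromen-2-one
Product: 6 3-{2-[(tert-butyldimethylsilyl)oxy]-4-methylphenyl}propanoic acid, via disodium salt 4 (not isolated), via bis-silyl derivative 5 (not isolated)
Conditions: NaOH (2.1 equiv), H2O–THF, rt, evaporate; TBSCl (2.4 equiv), DMF, rt; AcOH–H2O–THF, rt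
Reagents that add atoms: sodium hydroxide [Na+].[OH-]; tert-butyldimethylsilyl chloride CC(C)(C)[Si](C)(C)Cl
Why: Saponification opens the aryl lactone, silylation caps phenoxide and carboxylate, and the much more labile silyl ester is then hydrolysed selectively, leaving the phenol as the silyl ether that later becomes the C10 silyl enol ether; no stereocentre.

**Step 3**
Reactants: 6 3-{2-[(tert-butyldimethylsilyl)oxy]-4-methylphenyl}propanoic acid
Product: 8 4-{2-[(tert-butyldimethylsilyl)oxy]-4-methylphenyl}-1-diazobutan-2-one, via acid chloride 7 (not isolated)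
Conditions: (COCl)2, DMF (cat.), CH2Cl2, 0 °C to rt, evaporate; CH2N2 (excess), Et2O, 0 °C
Reagents that add atoms: diazomethane C=[N+]=[N-]
Why: Standard diazoketone synthesis by acylation of diazomethane with the acid chloride (first half of the Arndt–Eistert sequence), a second equivalent of diazomethane taking up HCl; no stereocentre.

**Step 4 (key step)**
Reactants: 8 4-{2-[(tert-butyldimethylsilyl)oxy]-4-methylphenyl}-1-diazobutan-2-one
Product: 10 (8aR)-4-[(tert-butyldimethylsilyl)oxy]-6-methyl-3,8a-dihydroazulen-1(2H)-one, via norcaradiene 9 (not isolated)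
Conditions: CuCl (5 mol%), Na[B(C6H3-3,5-(CF3)2)4] (6 mol%), t-Bu-box (6 mol%) as the single enantiomer giving (8aR)-10, CH2Cl2, 40 °C, slow addition of 8
Reagents that add atoms: none
Why: Intramolecular Buchner reaction: the copper carbene cyclopropanates the unsubstituted ipso/ortho bond of the arene (the silyloxy-bearing side is blocked) to norcaradiene 9, whose 6π-electrocyclic opening gives the cycloheptatriene with both rings in place; the chiral bis(oxazoline) ligand on monovalent copper selects the face of the arene and sets C8a (= C5) as R, as in known copper–bis(oxazoline) azulenone syntheses.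

**Step 5**
Reactants: 10 (8aR)-4-[(tert-butyldimethylsilyl)oxy]-6-methyl-3,8a-dihydroazulen-1(2H)-one
Product: 11 (1S,5R,10S)-10-[(tert-butyldimethylsilyl)oxy]-11,12,13-trinor-10,15-cyclodauca-6,8-dien-4-one
Conditions: Et2Zn, CH2I2, CH2Cl2, 0 °C
Reagents that add atoms: diiodomethane ICI
Why: Simmons–Smith (Furukawa) cyclopropanation is fastest at the electron-rich silyl enol ether bond of the 2-siloxytriene, and the carbenoid approaches C1=C10 anti to C6 (the out-of-plane allylic substituent on C5), that is on the face of 5-H, which fixes C1 (future angular methyl cis to 5-H) and C10.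

**Step 6**
Reactants: 11 (1S,5R,10S)-10-[(tert-butyldimethylsilyl)oxy]-11,12,13-trinor-10,15-cyclodauca-6,8-dien-4-one
Product: 12 (1S,4R,5R,10S)-10-[(tert-butyldimethylsilyl)oxy]-10,15-cyclodauca-6,8-dien-4-ol
Conditions: i-PrMgCl, LaCl3·2LiCl, THF, −78 to −20 °C; aq. NH4Cl
Reagents that add atoms: isopropylmagnesium chloride CC(C)[Mg]Cl
Why: Lanthanide-promoted Grignard 1,2-addition (suppresses enolisation and reduction of the hindered ketone); the nucleophile attacks C4=O anti to the C5–C6 bond, on the face of 5-H, so isopropyl ends cis to 5-H and the hydroxyl on the opposite face (4R).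

**Step 7**
Reactants: 12 (1S,4R,5R,10S)-10-[(tert-butyldimethylsilyl)oxy]-10,15-cyclodauca-6,8-dien-4-ol
Product: 13 (1S,4R,5S,6S,7R,10S)-10-[(tert-butyldimethylsilyl)oxy]-6,7-epoxy-10,15-cyclodauc-8-en-4-ol
Conditions: VO(acac)2 (5 mol%), t-BuOOH, CH2Cl2, 0 °C to rt
Reagents that add atoms: tert-butyl hydroperoxide CC(C)(C)OO
Why: Vanadium-catalysed hydroxyl-directed epoxidation: only C6=C7 is homoallylic to the tertiary OH, and the vanadate ester delivers oxygen to the face syn to that OH, giving the epoxide with C6–O cis to 4-OH and trans to 5-H while the undirected C8=C9 bond is left.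

**Step 8**
Reactants: 13 (1S,4R,5S,6S,7R,10S)-10-[(tert-butyldimethylsilyl)oxy]-6,7-epoxy-10,15-cyclodauc-8-en-4-ol
Product: 15 (1R,4R,5S,6S,7R)-6,7-epoxy-4-hydroxydauc-8-en-10-one, via cyclopropanol 14 (not isolated)
Conditions: Bu4NF·3H2O, THF, 0 °C
Reagents that add atoms: none
Why: Fluoride removes the silyl group and the cyclopropanolate opens at the bond to the unsubstituted CH2 (homoenolate protonation, Conia-type α-methylation), giving the C10 ketone conjugated with C8=C9 and the angular methyl on C1 with retention, so 1-CH3 is cis to 5-H.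

**Step 9**
Reactants: 15 (1R,4R,5S,6S,7R)-6,7-epoxy-4-hydroxydauc-8-en-10-one
Product: 16 (1R,4R,5S,6R)-4,6-dihydroxydauc-8-en-10-one
Conditions: Pd2(dba)3·CHCl3 (2.5 mol%), n-Bu3P (10 mol%), HCO2H, Et3N, THF, rt
Reagents that add atoms: none
Why: Tsuji hydrogenolysis of an alkenyl oxirane: zerovalent palladium ionises the allylic C7–O bond and hydride from formate goes to C7, the allyl terminus remote from the carbonyl, giving the δ-hydroxy-α,β-enone with C7H2; the C6–O bond is untouched, so C6 keeps its configuration (now R).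

**Step 10**
Reactants: 16 (1R,4R,5S,6R)-4,6-dihydroxydauc-8-en-10-one; 17 4-acetoxybenzoyl chloride
Product: 18 (1R,4R,5S,6R)-4-hydroxy-10-oxodauc-8-en-6-yl 4-acetoxybenzoate
Conditions: pyridine, DMAP (cat.), CH2Cl2, 0 °C
Reagents that add atoms: none
Why: DMAP-catalysed acylation; the secondary 6-OH reacts while the tertiary 4-OH is inert, and the acetate keeps the phenol from being acylated.

**Step 11**
Reactants: 18 (1R,4R,5S,6R)-4-hydroxy-10-oxodauc-8-en-6-yl 4-acetoxybenzoate
Product: 19 (1R,4R,5S,6R,10S)-4,10-dihydroxydauc-8-en-6-yl 4-acetoxybenzoate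
Conditions: (R)-2-methyl-CBS-oxazaborolidine (20 mol%), catecholborane, toluene, −78 °C; MeOH, pH 7 buffer
Reagents that add atoms: none
Why: Corey–Bakshi–Shibata reduction: with the fully substituted C1 side as the large group and the vinylic C9 side as the small group, the (R)-oxazaborolidine delivers hydride to the ketone face that carries the angular methyl, giving the (10S) allylic alcohol by 1,2-reduction and leaving the esters.

**Step 12**
Reactants: 19 (1R,4R,5S,6R,10S)-4,10-dihydroxydauc-8-en-6-yl 4-acetoxybenzoate; 20 (E)-2-methylbut-2-enoyl chloride (tigloyl chloride)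
Product: 21 (1R,4R,5S,6R,10S)-6-(4-acetoxybenzoyloxy)-4-hydroxydauc-8-en-10-yl (E)-2-methylbut-2-enoate
Conditions: pyridine, DMAP, CH2Cl2, 0 °C to rt
Reagents that add atoms: none
Why: Acylation of the secondary allylic alcohol with the (E)-acid chloride under pyridine/DMAP (no strong base, so no vinylketene formation or E/Z scrambling); the tertiary 4-OH does not react.

**Step 13**
Reactants: 21 (1R,4R,5S,6R,10S)-6-(4-acetoxybenzoyloxy)-4-hydroxydauc-8-en-10-yl (E)-2-methylbut-2-enoate
Product: 22 (1R,4R,5S,6R,10S)-4-hydroxy-6-(4-hydroxybenzoyloxy)dauc-8-en-10-yl (E)-2-methylbut-2-enoate (CNP0273650.13)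
Conditions: NH3 (7 M in MeOH), 0 °C
Reagents that add atoms: none
Why: Chemoselective ammonolysis: the aryl acetate is far more electrophilic than the hindered alkyl benzoate and the tiglate, so only the phenol is unmasked.

**Compound list**
1 | 3-methylphenol (m-cresol) | Cc1cccc(O)c1 | starting material
2 | acrylic acid | C=CC(=O)O | starting material
3 | 7-methyl-3,4-dihydro-2H-chromen-2-one | Cc1ccc2CCC(=O)Oc2c1 | intermediate
4 | disodium 3-(4-methyl-2-oxidophenyl)propanoate | Cc1ccc(CCC(=O)[O-])c([O-])c1.[Na+].[Na+] | intermediate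
5 | tert-butyldimethylsilyl 3-{2-[(tert-butyldimethylsilyl)oxy]-4-methylphenyl}propanoate | Cc1ccc(CCC(=O)O[Si](C)(C)C(C)(C)C)c(O[Si](C)(C)C(C)(C)C)c1 | intermediate
6 | 3-{2-[(tert-butyldimethylsilyl)oxy]-4-methylphenyl}propanoic acid | Cc1ccc(CCC(=O)O)c(O[Si](C)(C)C(C)(C)C)c1 | intermediate
7 | 3-{2-[(tert-butyldimethylsilyl)oxy]-4-methylphenyl}propanoyl chloride | Cc1ccc(CCC(=O)Cl)c(O[Si](C)(C)C(C)(C)C)c1 | intermediate
8 | 4-{2-[(tert-butyldimethylsilyl)oxy]-4-methylphenyl}-1-diazobutan-2-one | Cc1ccc(CCC(=O)C=[N+]=[N-])c(O[Si](C)(C)C(C)(C)C)c1 | intermediate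
9 | norcaradiene valence isomer of 10 (cyclopropane C1–C5–C6; five- and six-membered rings cis-fused to it) | CC(C)(C)[Si](C)(C)OC1=CC(C)=C[C@@H]3[C@@H]2[C@]13CCC2=O | intermediate
10 | (8aR)-4-[(tert-butyldimethylsilyl)oxy]-6-methyl-3,8a-dihydroazulen-1(2H)-one (C8a = C5) | CC1=CC(O[Si](C)(C)C(C)(C)C)=C2CCC(=O)[C@@H]2C=C1 | intermediate
11 | (1S,5R,10S)-10-[(tert-butyldimethylsilyl)oxy]-11,12,13-trinor-10,15-cyclodauca-6,8-dien-4-one (cyclopropane CH2 cis to 5-H) | CC(C)(C)[Si](C)(C)O[C@@]13C=C(C)C=C[C@@H]2[C@@]1(C3)CCC2=O | intermediate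
12 | (1S,4R,5R,10S)-10-[(tert-butyldimethylsilyl)oxy]-10,15-cyclodauca-6,8-dien-4-ol (isopropyl cis to 5-H) | CC(C)(C)[Si](C)(C)O[C@@]13C=C(C)C=C[C@@H]2[C@@]1(C3)CC[C@@]2(O)C(C)C | intermediate
13 | (1S,4R,5S,6S,7R,10S)-10-[(tert-butyldimethylsilyl)oxy]-6,7-epoxy-10,15-cyclodauc-8-en-4-ol (epoxide cis to 4-OH) | CC(C)(C)[Si](C)(C)O[C@@]13C=C(C)[C@H]4O[C@H]4[C@@H]2[C@@]1(C3)CC[C@@]2(O)C(C)C | intermediate
14 | (1S,4R,5S,6S,7R,10S)-6,7-epoxy-10,15-cyclodauc-8-ene-4,10-diol | O[C@@]13C=C(C)[C@H]4O[C@H]4[C@@H]2[C@@]1(C3)CC[C@@]2(O)C(C)C | intermediate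
15 | (1R,4R,5S,6S,7R)-6,7-epoxy-4-hydroxydauc-8-en-10-one (1-CH3 cis to 5-H) | O=C1C=C(C)[C@H]2O[C@H]2[C@@H]3[C@@]1(C)CC[C@@]3(O)C(C)C | intermediate
16 | (1R,4R,5S,6R)-4,6-dihydroxydauc-8-en-10-one | O=C1C=C(C)C[C@@H](O)[C@@H]2[C@@]1(C)CC[C@@]2(O)C(C)C | intermediate
17 | 4-acetoxybenzoyl chloride | CC(=O)Oc1ccc(cc1)C(Cl)=O | starting material
18 | (1R,4R,5S,6R)-4-hydroxy-10-oxodauc-8-en-6-yl 4-acetoxybenzoate | O=C1C=C(C)C[C@@H](OC(=O)c3ccc(OC(C)=O)cc3)[C@@H]2[C@@]1(C)CC[C@@]2(O)C(C)C | intermediate
19 | (1R,4R,5S,6R,10S)-4,10-dihydroxydauc-8-en-6-yl 4-acetoxybenzoate | O[C@H]1C=C(C)C[C@@H](OC(=O)c3ccc(OC(C)=O)cc3)[C@@H]2[C@@]1(C)CC[C@@]2(O)C(C)C | intermediate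
20 | (E)-2-methylbut-2-enoyl chloride (tigloyl chloride) | C/C=C(\C)C(Cl)=O | starting material
21 | (1R,4R,5S,6R,10S)-6-(4-acetoxybenzoyloxy)-4-hydroxydauc-8-en-10-yl (E)-2-methylbut-2-enoate | C/C=C(\C)C(=O)O[C@H]1C=C(C)C[C@@H](OC(=O)c3ccc(OC(C)=O)cc3)[C@@H]2[C@@]1(C)CC[C@@]2(O)C(C)C | intermediate
22 | (1R,4R,5S,6R,10S)-4-hydroxy-6-(4-hydroxybenzoyloxy)dauc-8-en-10-yl (E)-2-methylbut-2-enoate | C/C=C(\C)C(=O)O[C@H]1C=C(C)C[C@@H](OC(=O)c2ccc(O)cc2)[C@@H]2[C@@]1(C)CC[C@@]2(O)C(C)C | target

**Step count**
Total: 13 steps. Longest linear sequence: 13 steps (1 to 22).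

**Steps most likely to fail and their fallbacks**

Step 4. The enantioselectivity and chemoselectivity of the Buchner reaction with an ortho-silyloxy arene are unproven (aromatic C–H insertion to a 2-tetralone or a modest ee are the likely failures). The fallback sets out from 8 and comes back at 11, and replaces asymmetric catalysis by resolution. Achiral Rh2(OAc)4 (1 mol%, CH2Cl2, 40 °C) converts 8, through 9 and the mirror-image norcaradiene F1, into the racemate, that is 10 together with the (8aS)-azulenone F2. The conditions of step 5 then give the racemic cyclopropyl ketone, 11 together with the (1R,5S,10R)-ketone F3. The enantiomers are separated by preparative supercritical-fluid chromatography on a cellulose tris(3,5-dimethylphenylcarbamate) phase, and 11 goes on into step 6.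

Step 5. The tetrasubstituted silyl enol ether is hindered, and zinc salts may isomerise the β,γ-unsaturated ketone or aromatise the norcaradiene form. The fallback sets out from 10 and comes back at 15, and installs the angular methyl by enolate alkylation instead of cyclopropanation. i-PrMgCl/LaCl3·2LiCl (THF, −78 °C) first adds to the ketone of 10 anti to C6 to give the trienyl carbinol F4. MeLi (2.2 equiv, THF, 0 °C) then cleaves the silyl enol ether to the lithium enolate, which MeI (−40 °C) methylates at C1 on the face of 5-H to give the dienone carbinol F5. VO(acac)2/t-BuOOH (CH2Cl2, rt), directed by the 4-OH, epoxidises the C6=C7 bond of F5 to give 15.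

Step 11. Next to the quaternary C1, the substrate's own bias (hydride anti to the angular methyl) may override the reagent and give the 10-epimer. The fallback sets out from 18 and comes back at 21, and sets C10 by inversion. (S)-2-methyl-CBS-oxazaborolidine with catecholborane (toluene, −78 °C) is used to make the (10R)-alcohol F6 on purpose. A Mitsunobu esterification with tiglic acid (PPh3, DIAD, toluene, 0 °C to rt) then displaces the activated allylic oxygen with inversion and gives 21 directly.

**Further compounds**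
F1 | step 4 | mirror-image norcaradiene (enantiomer of 9) | CC(C)(C)[Si](C)(C)OC1=CC(C)=C[C@H]3[C@H]2[C@@]13CCC2=O
F2 | step 4 | (8aS)-4-[(tert-butyldimethylsilyl)oxy]-6-methyl-3,8a-dihydroazulen-1(2H)-one | CC1=CC(O[Si](C)(C)C(C)(C)C)=C2CCC(=O)[C@H]2C=C1
F3 | step 4 | (1R,5S,10R)-10-[(tert-butyldimethylsilyl)oxy]-11,12,13-trinor-10,15-cyclodauca-6,8-dien-4-one | CC(C)(C)[Si](C)(C)O[C@]13C=C(C)C=C[C@H]2[C@]1(C3)CCC2=O
F4 | step 5 | (4R,5R)-10-[(tert-butyldimethylsilyl)oxy]-15-nordauca-1(10),6,8-trien-4-ol | CC1=CC(O[Si](C)(C)C(C)(C)C)=C2CC[C@@](O)(C(C)C)[C@@H]2C=C1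
F5 | step 5 | (1R,4R,5R)-4-hydroxydauca-6,8-dien-10-one | O=C1C=C(C)C=C[C@@H]2[C@@]1(C)CC[C@@]2(O)C(C)C
F6 | step 11 | (1R,4R,5S,6R,10R)-4,10-dihydroxydauc-8-en-6-yl 4-acetoxybenzoate | O[C@@H]1C=C(C)C[C@@H](OC(=O)c3ccc(OC(C)=O)cc3)[C@@H]2[C@@]1(C)CC[C@@]2(O)C(C)C
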